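**Plan**
- Retrosynthesis: the N-Boc derivative of the 20-membered bis-lactam is cut at the C9b–CH=CH enamide alkene (intramolecular Horner–Wadsworth–Emmons reaction) and at the aryl C8–alkene bond (Heck reaction). This releases a spermidine-derived acrylamide/phosphonoacetamide linker and a tricyclic bromo diol.
- The cyclohexanone ring of the tricycle is then cut at C2–C3 and C1–C9b (dibenzofuran numbering), which removes a two-carbon vinyl unit and leaves a 2,3-disubstituted dihydrobenzofuran diester.
- Forward order: dihydrofuran ring by rhodium-carbene C–H insertion, cyclohexanone ring by one vinylation/Michael cascade, linker joined by Heck coupling, macrocycle closed by olefination, Boc removed last.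
- Stereochemistry: C4a is set by the chiral dirhodium catalyst in the C–H insertion; the quaternary C9b is set by relay from C4a, because only the cis ring fusion can form; both alkenes are E from the Heck and Horner–Wadsworth–Emmons steps.
- Feature used: the ketone carbon C3 and the benzylic quaternary carbon C9b are linked through C4–C4a. C3 is a carboxyl-level electrophile, and C9b, α to the carbon that becomes the enamide arm, is an ester enolate, so one vinyl unit can be stitched between them; the C4a–O bond of the dihydrofuran ring dictates the face on which the six-membered ring closes.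

Key step: step 4

Remark: dirhodium tetrakis[N-phthaloyl-(R)-tert-leucinate], Rh2(R-PTTL)4, is assumed to give the (2R) ester 5; if the sense of induction is the opposite, the (S)-configured catalyst is used and nothing else changes.

Step 1
Reactants: 1 methyl 2-(5-bromo-2-hydroxyphenyl)acetate; 2 methyl acrylate
Product: 3 methyl 3-[4-bromo-2-(2-methoxy-2-oxoethyl)phenoxy]propanoate
Conditions: 2 (3 equiv), PMe3 (10 mol%), MeCN, 25 → 50 °C
Reagents that add atoms: none
Why: Phosphine-catalysed oxa-Michael addition, in which the phosphonium enolate formed from PMe3 and the acrylate deprotonates the phenol (far more acidic than the arylacetate CH2) and the phenoxide adds to a second acrylate; no stereocenter is formed.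

Step 2
Reactants: 3 methyl 3-[4-bromo-2-(2-methoxy-2-oxoethyl)phenoxy]propanoate
Product: 4 methyl 2-[5-bromo-2-(3-methoxy-3-oxopropoxy)phenyl]-2-diazoacetate
Conditions: p-ABSA (1.3 equiv), DBU (1.5 equiv), MeCN, 0 °C → rt
Reagents that add atoms: 4-acetamidobenzenesulfonyl azide (p-ABSA), CC(=O)Nc1ccc(cc1)S(=O)(=O)N=[N+]=[N-]
Why: Regitz diazo transfer, in which DBU deprotonates only the benzylic, ester-activated CH2 and the enolate takes the terminal nitrogen atoms of the sulfonyl azide; no stereocenter is formed.

Step 3
Reactants: 4 methyl 2-[5-bromo-2-(3-methoxy-3-oxopropoxy)phenyl]-2-diazoacetate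
Product: 5 methyl (2R,3R)-5-bromo-2-(2-methoxy-2-oxoethyl)-2,3-dihydro-1-benzofuran-3-carboxylate (cis; any C3 epimer is carried along)
Conditions: Rh2(R-PTTL)4 (1 mol%), toluene, −60 → −20 °C
Reagents that add atoms: none
Why: Intramolecular 1,5 C–H insertion of the donor/acceptor rhodium carbene into the oxygen-activated OCH2 group (the CH2 next to the ester is deactivated) should close the dihydrofuran ring, and the chiral carboxylate ligands differentiate the two enantiotopic hydrogens and so set C2, with C3 forming cis to it.

Step 4
Reactants: 5 methyl (2R,3R)-5-bromo-2-(2-methoxy-2-oxoethyl)-2,3-dihydro-1-benzofuran-3-carboxylate; 6 vinylmagnesium bromide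
Product: 9 methyl (4aR,9bS)-8-bromo-3-oxo-2,3,4,4a-tetrahydrodibenzo[b,d]furan-9b(1H)-carboxylate, via lithium enolate 7 (not isolated), via vinyl ketone enolate 8 (not isolated)
Conditions: LiN(SiMe3)2 (1.05 equiv), THF, −78 °C; then CH2=CHMgBr (1.1 equiv, slow addition), −78 → 0 °C; aq. NH4Cl
Reagents that add atoms: none
Why: Proposed new method: the more acidic α-aryl ester of 5 is first converted into lithium enolate 7, which masks that ester, so the Grignard reagent 6 attacks only the side-chain ester (addition–elimination, new C2–C3 bond), and the collapsing tetrahedral intermediate releases vinyl ketone 8 next to the enolate, which closes by intramolecular Michael addition (new C1–C9b bond) to the enolate of 9. The closest known reaction types are the conversion of esters or amides into vinyl ketones by vinyl Grignard reagents with in situ Michael trapping of the enone by amines, and base-mediated intramolecular Michael additions of α-aryl ester enolates that build benzylic quaternary carbons in Robinson-type and double Michael annulations. The cyclohexanone ring closes in a 6-endo-trig mode with the enolate double bond exocyclic to the new ring. The new quaternary stereocenter C9b is controlled by C4a, because the short C4–C3 bridge can reach only the face of the planar enolate that carries the C4a side chain, so only the cis-fused ring should form; the C3 center of 5 is erased in 7 and its configuration does not matter. The step needs chemoselectivity between the two esters (secured by prior enolization of the more acidic one), mono-addition of the Grignard reagent (secured by slow addition of about one equivalent, by the intramolecular trap being faster than a second bimolecular addition, and by the product being an unreactive enolate) and retention at C4a (secured because loss of the ring oxygen from enolate 7 would be the reverse of a disfavoured 5-endo-trig closure and because no free base remains to deprotonate next to the new ketone before the ring closes).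

Step 5
Reactants: 9 methyl (4aR,9bS)-8-bromo-3-oxo-2,3,4,4a-tetrahydrodibenzo[b,d]furan-9b(1H)-carboxylate
Product: 10 (4aR,9bR)-8-bromo-9b-(hydroxymethyl)-1,2,3,4,4a,9b-hexahydrodibenzo[b,d]furan-3-ol (mixture of C3 epimers)
Conditions: iBu2AlH (5 equiv), CH2Cl2, −78 → 0 °C; aq. KNaC4H4O6
Reagents that add atoms: none
Why: Hydride reduction of the hindered ester and the ketone by iBu2AlH leaves the aryl bromide untouched; the new carbinol center at C3 is not controlled and is removed again in step 10.

Step 6
Reactants: 11 tert-butyl (4-aminobutyl)[3-(tert-butoxycarbonylamino)propyl]carbamate (N1,N4-bis-Boc-spermidine); 12 2-(diethoxyphosphoryl)acetic acid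
Product: 13 tert-butyl {4-[2-(diethoxyphosphoryl)acetamido]butyl}[3-(tert-butoxycarbonylamino)propyl]carbamate
Conditions: EDC·HCl, HOBt, iPr2NEt, CH2Cl2, 0 °C → rt
Reagents that add atoms: none
Why: Carbodiimide amide coupling at the only free amine of 11, the primary amine at the four-carbon end; no stereocenter is formed.

Step 7
Reactants: 13 tert-butyl {4-[2-(diethoxyphosphoryl)acetamido]butyl}[3-(tert-butoxycarbonylamino)propyl]carbamate
Product: 14 N-{4-[(3-aminopropyl)amino]butyl}-2-(diethoxyphosphoryl)acetamide (free base)
Conditions: CF3CO2H/CH2Cl2 (1:3), 0 °C → rt; then basic ion-exchange resin, MeOH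
Reagents that add atoms: none
Why: Acidolysis of both tert-butyl carbamates, with the amide and the phosphonate ester stable to CF3CO2H.

Step 8
Reactants: 14 N-{4-[(3-aminopropyl)amino]butyl}-2-(diethoxyphosphoryl)acetamide; 15 N-succinimidyl acrylate
Product: 17 tert-butyl [3-(acryloylamino)propyl]{4-[2-(diethoxyphosphoryl)acetamido]butyl}carbamate (the linker), via monoacrylamide 16 (not isolated)
Conditions: 15 (1.0 equiv), CH2Cl2, −40 °C; then Boc2O (1.2 equiv), Et3N, −40 °C → rt
Reagents that add atoms: di-tert-butyl dicarbonate, CC(C)(C)OC(=O)OC(=O)OC(C)(C)C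
Why: Chemoselective acylation, in which the unhindered primary amine should attack the active ester much faster than the secondary amine at low temperature, and the remaining secondary amine is then capped as its carbamate in the same flask.

Step 9
Reactants: 10 (4aR,9bR)-8-bromo-9b-(hydroxymethyl)-1,2,3,4,4a,9b-hexahydrodibenzo[b,d]furan-3-ol; 17 tert-butyl [3-(acryloylamino)propyl]{4-[2-(diethoxyphosphoryl)acetamido]butyl}carbamate
Product: 18 (E)-cinnamamide diol: compound 10 in which the C8 bromine is replaced by (E)-CH=CH–C(=O)NH(CH2)3N(Boc)(CH2)4NHC(=O)CH2P(=O)(OEt)2 (4aR,9bR; C3 epimers)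
Conditions: Pd(OAc)2 (5 mol%), P(o-tol)3 (15 mol%), Et3N, DMF, 100 °C
Reagents that add atoms: none
Why: Mizoroki–Heck reaction, in which oxidative addition of the aryl bromide to zerovalent palladium, syn insertion of the terminal acrylamide and syn β-hydride elimination should give the (E)-cinnamamide, with alcohols, carbamate and phosphonate as spectators.

Step 10
Reactants: 18 (E)-cinnamamide diol
Product: 19 keto aldehyde: the (4aR,9bS)-3-oxo-9b-formyl compound that corresponds to 18
Conditions: Dess–Martin periodinane (3 equiv), NaHCO3, CH2Cl2, 0 °C → rt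
Reagents that add atoms: none
Why: Dess–Martin oxidation of the neopentyl primary and the secondary alcohol under buffered conditions; the aldehyde has no α-hydrogen, so C9b cannot epimerize.

Step 11
Reactants: 19 keto aldehyde
Product: 20 N-Boc macrocycle: the tert-butyl carbamate of the target at its secondary amine
Conditions: LiCl (10 equiv), iPr2NEt (5 equiv), MeCN, 1 mM (slow addition of 19), 25 → 50 °C
Reagents that add atoms: none
Why: Intramolecular Horner–Wadsworth–Emmons olefination under mild LiCl/amine conditions at high dilution, in which the stabilized phosphonoacetamide anion should react with the aldehyde and not with the ketone and give the (E)-enamide that closes the 20-membered ring.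

Step 12
Reactants: 20 N-Boc macrocycle
Product: 21 CNP0415009.1
Conditions: CF3CO2H/CH2Cl2 (1:4), 0 °C → rt; then basic ion-exchange resin
Reagents that add atoms: none
Why: Acidolysis of the carbamate frees the secondary amine, while the ketone, the aryl ether and both unsaturated amides are stable to CF3CO2H.

**Compound list**
1 | methyl 2-(5-bromo-2-hydroxyphenyl)acetate | COC(=O)Cc1cc(Br)ccc1O | starting material
2 | methyl acrylate | C=CC(=O)OC | starting material
3 | methyl 3-[4-bromo-2-(2-methoxy-2-oxoethyl)phenoxy]propanoate | COC(=O)CCOc1ccc(Br)cc1CC(=O)OC | intermediate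
4 | methyl 2-[5-bromo-2-(3-methoxy-3-oxopropoxy)phenyl]-2-diazoacetate | COC(=O)CCOc1ccc(Br)cc1C(=[N+]=[N-])C(=O)OC | intermediate
5 | methyl (2R,3R)-5-bromo-2-(2-methoxy-2-oxoethyl)-2,3-dihydro-1-benzofuran-3-carboxylate | COC(=O)C[C@H]1Oc2ccc(Br)cc2[C@H]1C(=O)OC | intermediate
6 | vinylmagnesium bromide | C=C[Mg]Br | starting material
7 | lithium enolate of 5: lithium [(2R)-5-bromo-2-(2-methoxy-2-oxoethyl)-1-benzofuran-3(2H)-ylidene](methoxy)methanolate | COC(=O)C[C@H]1Oc2ccc(Br)cc2C1=C(OC)[O-].[Li+] | intermediate
8 | vinyl ketone enolate: lithium [(2R)-5-bromo-2-(2-oxobut-3-en-1-yl)-1-benzofuran-3(2H)-ylidene](methoxy)methanolate | C=CC(=O)C[C@H]1Oc2ccc(Br)cc2C1=C(OC)[O-].[Li+] | intermediate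
9 | methyl (4aR,9bS)-8-bromo-3-oxo-2,3,4,4a-tetrahydrodibenzo[b,d]furan-9b(1H)-carboxylate | O=C1CC[C@]2(C(=O)OC)c3cc(Br)ccc3O[C@@H]2C1 | intermediate
10 | (4aR,9bR)-8-bromo-9b-(hydroxymethyl)-1,2,3,4,4a,9b-hexahydrodibenzo[b,d]furan-3-ol (C3 epimers) | OC1CC[C@]2(CO)c3cc(Br)ccc3O[C@@H]2C1 | intermediate
11 | tert-butyl (4-aminobutyl)[3-(tert-butoxycarbonylamino)propyl]carbamate | NCCCCN(CCCNC(=O)OC(C)(C)C)C(=O)OC(C)(C)C | starting material
12 | 2-(diethoxyphosphoryl)acetic acid | OC(=O)CP(=O)(OCC)OCC | starting material
13 | tert-butyl {4-[2-(diethoxyphosphoryl)acetamido]butyl}[3-(tert-butoxycarbonylamino)propyl]carbamate | CCOP(=O)(OCC)CC(=O)NCCCCN(CCCNC(=O)OC(C)(C)C)C(=O)OC(C)(C)C | intermediate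
14 | N-{4-[(3-aminopropyl)amino]butyl}-2-(diethoxyphosphoryl)acetamide | CCOP(=O)(OCC)CC(=O)NCCCCNCCCN | intermediate
15 | N-succinimidyl acrylate | C=CC(=O)ON1C(=O)CCC1=O | starting material
16 | monoacrylamide: N-{3-[(4-{[2-(diethoxyphosphoryl)acetyl]amino}butyl)amino]propyl}acrylamide | C=CC(=O)NCCCNCCCCNC(=O)CP(=O)(OCC)OCC | intermediate
17 | tert-butyl [3-(acryloylamino)propyl]{4-[2-(diethoxyphosphoryl)acetamido]butyl}carbamate | C=CC(=O)NCCCN(C(=O)OC(C)(C)C)CCCCNC(=O)CP(=O)(OCC)OCC | intermediate
18 | (E)-cinnamamide diol (10 with C8–Br replaced by the (E)-acrylamide arm of 17; 4aR,9bR; C3 epimers) | OC1CC[C@]2(CO)c3cc(/C=C/C(=O)NCCCN(C(=O)OC(C)(C)C)CCCCNC(=O)CP(=O)(OCC)OCC)ccc3O[C@@H]2C1 | intermediate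
19 | keto aldehyde ((4aR,9bS)-3-oxo-9b-formyl compound that corresponds to 18) | O=C1CC[C@]2(C=O)c3cc(/C=C/C(=O)NCCCN(C(=O)OC(C)(C)C)CCCCNC(=O)CP(=O)(OCC)OCC)ccc3O[C@@H]2C1 | intermediate
20 | N-Boc macrocycle (tert-butyl carbamate of 21 at the secondary amine) | O=C1CC[C@]23/C=C/C(=O)NCCCCN(C(=O)OC(C)(C)C)CCCNC(=O)/C=C/c4ccc(c2c4)O[C@@H]3C1 | intermediate
21 | CNP0415009.1 | O=C1CC[C@]23/C=C/C(=O)NCCCCNCCCNC(=O)/C=C/c4ccc(c2c4)O[C@@H]3C1 | target

**Step count and risks**
Total step count: 12. Longest linear sequence: 9 steps (steps 1 to 5 and 9 to 12); steps 6 to 8 make the linker in a side branch.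

Steps most likely to fail:

1. Step 4 (Proposed new method). What may go wrong: a second Grignard addition to the vinyl ketone before the ring closes, or loss of configuration at C4a through reversible β-elimination of the phenoxide while C3 is still an enolate. Fallback, from 5 back to 9, by known reactions: the side-chain ester of 5 is converted selectively into methyl (2R,3R)-5-bromo-2-{2-[methoxy(methyl)amino]-2-oxoethyl}-2,3-dihydro-1-benzofuran-3-carboxylate F1 with MeNH(OMe)·HCl and iPrMgCl in THF at −20 °C, the ring ester being shielded as its magnesium enolate. F1 is treated with LiN(SiMe3)2 and then CH2=CHMgBr and quenched cold into aqueous acid, which should give the isolated methyl (2R,3R)-5-bromo-2-(2-oxobut-3-en-1-yl)-2,3-dihydro-1-benzofuran-3-carboxylate F2. F2 is then cyclized by intramolecular Michael addition with K2CO3 in MeCN to 9.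

2. Step 3. What may go wrong: poor enantioselection between the two hydrogens of an unbranched OCH2 group, or carbene dimerization instead of insertion. Fallback, from 4 back to 5: insertion with dirhodium tetraacetate, Rh2(OAc)4, in CH2Cl2 gives the racemic cis diester F3, which is resolved by preparative chromatography on a chiral stationary phase; the (2R,3R) enantiomer is 5 and the (2S,3S) enantiomer, methyl (2S,3S)-5-bromo-2-(2-methoxy-2-oxoethyl)-2,3-dihydro-1-benzofuran-3-carboxylate F4, is set aside.

3. Step 11. What may go wrong: intermolecular olefination (oligomerization) outrunning ring closure at the hindered neopentyl aldehyde. Fallback, from 10 back to 20, closing the ring at the aryl–alkene bond instead: 10 is oxidized with Dess–Martin periodinane to (4aR,9bS)-8-bromo-3-oxo-2,3,4,4a-tetrahydrodibenzo[b,d]furan-9b(1H)-carbaldehyde F5. Intermolecular Horner–Wadsworth–Emmons reaction of F5 with 17 (LiCl, iPr2NEt, MeCN) gives the open-chain bromo acrylamide F6. An intramolecular Heck reaction of F6 (Pd(OAc)2, P(o-tol)3, Et3N, DMF, high dilution, 100 °C) then gives 20.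

Further compounds
F1 | step 4 | methyl (2R,3R)-5-bromo-2-{2-[methoxy(methyl)amino]-2-oxoethyl}-2,3-dihydro-1-benzofuran-3-carboxylate | CON(C)C(=O)C[C@H]1Oc2ccc(Br)cc2[C@H]1C(=O)OC
F2 | step 4 | methyl (2R,3R)-5-bromo-2-(2-oxobut-3-en-1-yl)-2,3-dihydro-1-benzofuran-3-carboxylate | C=CC(=O)C[C@H]1Oc2ccc(Br)cc2[C@H]1C(=O)OC
F3 | step 3 | racemic cis-methyl 5-bromo-2-(2-methoxy-2-oxoethyl)-2,3-dihydro-1-benzofuran-3-carboxylate (1:1 mixture of enantiomers) | COC(=O)C[C@H]1Oc2ccc(Br)cc2[C@H]1C(=O)OC.COC(=O)C[C@@H]1Oc2ccc(Br)cc2[C@@H]1C(=O)OC
F4 | step 3 | methyl (2S,3S)-5-bromo-2-(2-methoxy-2-oxoethyl)-2,3-dihydro-1-benzofuran-3-carboxylate | COC(=O)C[C@@H]1Oc2ccc(Br)cc2[C@@H]1C(=O)OC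
F5 | step 11 | (4aR,9bS)-8-bromo-3-oxo-2,3,4,4a-tetrahydrodibenzo[b,d]furan-9b(1H)-carbaldehyde | O=C1CC[C@]2(C=O)c3cc(Br)ccc3O[C@@H]2C1
F6 | step 11 | open-chain bromo acrylamide: tert-butyl [3-(acryloylamino)propyl]{4-[(E)-3-((4aR,9bS)-8-bromo-3-oxo-2,3,4,4a-tetrahydrodibenzo[b,d]furan-9b(1H)-yl)acrylamido]butyl}carbamate | O=C1CC[C@]2(/C=C/C(=O)NCCCCN(C(=O)OC(C)(C)C)CCCNC(=O)C=C)c3cc(Br)ccc3O[C@@H]2C1
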